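## Structural features

The target is a labdane-type bicycle: a trans-fused decalin (ring A = C1–C5 and C10, ring B = C5–C10) with an exocyclic methylene on C8 (C17), an (E)-3-methylpenta-2,4-dienyl chain on C9 (C11–C16), an acetoxy group on C1, an angular methyl on C10, and a methyl plus a methyl ester (C19) on C4. Five stereocentres are contiguous, C4–C5–C10–C1 along ring A with C9 attached to C10, and C4 and C10 are quaternary. The configuration is 1S,4R,5S,9R,10S: the acetoxy group, the C10 methyl, the side chain and the ester lie on one face, H5 and H9 on the other, and the C4 ester is syn-axial to the C10 methyl. The conjugated diene (acid, heat, oxidants), the exocyclic alkene (acid-induced migration into the ring) and the secondary acetate (bases, nucleophiles) are fragile; the axial ester is robust. The real difficulty is quaternary C10, which is flanked by the neopentyl carbinol C1 (oxygen cis to the methyl), by C5 and by C9, whose equatorial side chain is in a syn-pentane contact with the C1 oxygen. The key step exploits the array O–C1–C10–C9–C8: a carbinol carbon bonded to a quaternary carbon, next to a carbon that needs only a traceless activating group, next to an sp2 carbon. This array maps onto a ketyl carbon, the β- and α-carbons of an unsaturated ester and an acyl carbon, so a single chain with a C1 aldehyde, a C10=C9 enoate and a C8 ester folds into rings A and B from the one preset centre C5. The configurations of the key-step precursor and product were checked against the target and are mutually consistent, so nothing needed correcting; the descriptor at C5 changes (R before C4 is quaternary, S after) with no change in space.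

## Logic of the disconnections

23 ⇒ 22. Cut the O–acyl bond at C1. The acetate would not survive the ylide and amide bases used earlier, so it goes on last. The forward step must acylate a hindered equatorial alcohol without acid.

22 ⇒ 20. Cut C4–C18. The quaternary centre with the ester cis to the C10 methyl is the expected outcome of methylating an exocyclic ester enolate on the face away from the syn-axial methyl. C4 becomes a CH whose configuration is irrelevant. The forward step needs facial selectivity and tolerance of the free C1 alkoxide.

20 ⇒ 19. Cut C8=C17. The ketone is what the key step leaves at C8. The forward step must olefinate a hindered, enolizable ketone without losing C9.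

19 ⇒ 18. Add back the C9 ethyl ester and the second C4 methyl ester. The C9 ester gives regiocontrol for the side-chain bond and the gem-diester keeps C4 achiral. The forward step is a double dealkoxycarbonylation in the presence of the diene, with C9 protonated on the face away from the C10 methyl.

18 ⇒ 14 + 17. Cut C9–C11. C9 is the only doubly activated carbon, and the side chain arrives as an intact (E)-diene. The forward step must favour C- over O-alkylation at a carbon next to quaternary C10.

17 ⇒ 16 ⇒ 15. Bromide from the allylic alcohol, terminal alkene from the alkyne. The (E)-trisubstituted alkene is taken from a purchasable enynol.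

14 ⇒ 12. Cut C1–C10 and C8–C9: two rings, two skeletal bonds and three stereocentres go back to one acyclic aldehyde. The forward step needs a regiospecific C9 enolate, which only the radical–polar crossover provides, because a base would enolize C7. The constitution of 12 is kept and its design is tightened on three points. The ester types are matched to their roles: methyl at C8 as acyl acceptor, ethyl on the enoate as the poorer acceptor, and a gem-dimethyl diester at C4. The (E)-enoate places only H on C9 cis to C5, so allylic strain fixes the conformation. The conditions are aprotic, so the enolate lives long enough to acylate.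

12 ⇒ 10 + 11. Cut C3–C4. Conjugate addition of the malonate C–H to an enal delivers C1–C3 with C1 already at the aldehyde level. It is placed after the homologation to avoid a dialdehyde.

10 ⇒ 8 ⇒ 6 ⇒ 5. Cut C7–C8. The organocatalytic step leaves an aldehyde at C7, while ring B needs a carboxyl carbon at C8, so a one-carbon homologation of the derived acid is used. The forward steps must not disturb C5.

5 ⇒ 3 + 4. Cut C4–C5. This is the only bond made under catalyst control; every other stereocentre is relayed from C5. The forward step needs β- over δ-addition and high facial selectivity.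

3 ⇒ 1 + 2. Cut the C5=C6 alkene (labdane numbering), a two-carbon vinylogation of a purchasable aldehyde ester.

## Other disconnections considered

Alternative 1: Cut C1–C10 and C4–C5, building ring A by a [4+2] cycloaddition. The silyloxydiene A1 and the α-methyl enal A2 would combine under a chiral Lewis acid (for example a cationic oxazaborolidine) in an exo-selective Diels–Alder reaction to give A3.
- In its favour: it is convergent and sets C1, C10, C5 and C4 in one concerted, stereospecific step. The absolute configuration is controlled directly at the ring, and α-methyl enals have an inherent preference for the formyl-exo mode. On the construction of quaternary C10 next to the oxygenated C1 it is the better of the two plans.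
- Against it: A2 is a trisubstituted enal of low dienophilicity. Ring B, C9 and the side chain are all still missing after A3. Closing ring B from the formyl group and the bromoalkene (for instance with CrCl2/NiCl2) would leave an allylic alcohol at C9 and not the C9–C11 bond. The C2=C3 alkene must be reduced beside a bromoalkene. The C4 centre set in the cycloaddition is erased when C4 is made quaternary.
- Comparison: the two plans are equal at the end of ring A, since both finish C4 by the same enolate methylation. The chosen plan is stronger on ring B and C9, which its cascade delivers already activated, and should need fewer steps after the key step.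

Alternative 2: Cut C5–C10 and C3–C4. The acyclic vinyl ketone A4, with C9 preset, would be converted into its C10 enolate (LiN(SiMe3)2) or 2-silyloxydiene (Me3SiOTf, Et3N). A double Michael cascade would then close ring B and ring A to give A5.
- In its favour: both rings form in one polar cascade with the trans fusion set in chair transition states. A5 already carries the C8 methylene and the first side-chain carbons, so the C9 alkylation, the dealkoxycarbonylation at C9 and the methylenation are not needed. On ring B economy it is the better plan, and it needs no stoichiometric lanthanide.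
- Against it: C1 arrives as a ketone and needs a separate stereoselective reduction. The C1 ketone competes with the C4 ester in enolization, so the C4 methylation must wait. A4 is a polymerization-prone vinyl ketone with an allylic stereocentre next to an enolizable one, and its relative control over C10 and C5 rests on acyclic preferences. The silyl ether must still be elaborated into the (E)-diene.
- Comparison: the plans are equal in bond and ring count of the key step, and both make quaternary C10 by conjugate addition. The chosen plan has the shorter, configurationally simpler precursor (one stereocentre) and obtains the C1 oxygen with its configuration in the cascade itself. Overall step counts should be similar.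

Alternative 3: Cut C9–C10. The phenol A6, under a zerovalent palladium catalyst with a chiral phosphine, would ionize to a π-allyl complex that the phenolate attacks through its methyl-bearing ortho carbon, giving the dienone A7.
- In its favour: the arene supplies all ring A carbons, the C10 methyl, the C19 carboxyl and the C1 oxygen. C9 and C10 are set by the catalyst, the C8 methylene is in place, and the precursor is short and convergent. In precursor length and convergence it is the better plan.
- Against it: a phenolate with a para ester is a weak nucleophile. Blocked cyclohexa-2,4-dienones tend to dimerize by [4+2]. C5 and C4 are still sp2 after the key step, so the tetrasubstituted, ester-conjugated C4=C5 bond must be reduced with control at C5 beside the more easily reduced C8=C17 alkene. The C1 ketone must then be reduced and C4 methylated. Control of C9 relative to C10 depends on the π-allyl geometry as well as on the ligand.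
- Comparison: the plans are equal on the last C4 methylation. The chosen plan relays all its stereocentres from one secure centre and leaves ring A saturated with C1 and C5 already correct. The alternative reaches its key step in fewer steps but probably needs more, and less certain, steps afterwards.

Key step: step 7

Remark on the chemistry: 19 and 20 are carried as mixtures of C4 epimers because C4 is made planar in step 13, and 15 is taken to be purchasable as the pure (E)-isomer.

## Route

Step 1
Reactants: 1 ethyl (E)-3-methyl-4-oxobut-2-enoate; 2 (formylmethylene)triphenylphosphorane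
Product: 3 ethyl (2E,4E)-3-methyl-6-oxohexa-2,4-dienoate
Conditions: 2 (1.0 equiv), toluene, 80 °C
Reagents that add atoms: none
Why: Wittig olefination with a stabilized formyl ylide gives the (E)-alkene; the aldehyde of 1, activated by the conjugated ester, is more electrophilic than the dienal product, so one equivalent of 2 should stop at 3.

Step 2
Reactants: 3 ethyl (2E,4E)-3-methyl-6-oxohexa-2,4-dienoate; 4 dimethyl malonate
Product: 5 ethyl (2E,4R)-4-[bis(methoxycarbonyl)methyl]-3-methyl-6-oxohex-2-enoate
Conditions: (S)-2-{bis[3,5-bis(trifluoromethyl)phenyl][(trimethylsilyl)oxy]methyl}pyrrolidine (10 mol%), EtOH, 0 °C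
Reagents that add atoms: none
Why: Iminium-ion catalysed Michael addition of a malonate to an enal (diarylprolinol silyl ether catalysis): the malonate adds to the β-carbon (labdane C5) of the E,s-trans iminium ion on the face opposite the diarylsilyloxymethyl group, which for the (S)-catalyst gives the 4R centre. The δ-carbon is α to the ester and next to the γ-methyl, so 1,4- should win over 1,6-addition; this is the only centre made under catalyst control.

Step 3
Reactants: 5 ethyl (2E,4R)-4-[bis(methoxycarbonyl)methyl]-3-methyl-6-oxohex-2-enoate
Product: 6 (3R,4E)-3-[bis(methoxycarbonyl)methyl]-6-ethoxy-4-methyl-6-oxohex-4-enoic acid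
Conditions: NaClO2, NaH2PO4, 2-methyl-2-butene, t-BuOH/H2O, 0 °C → rt
Reagents that add atoms: sodium chlorite, [Na+].[O-]Cl=O
Why: Pinnick oxidation: chlorous acid oxidizes only the aldehyde, and the buffered medium with a hypochlorite scavenger leaves the malonate C–H, the enoate and the β-stereocentre untouched.

Step 4
Reactants: 6 (3R,4E)-3-[bis(methoxycarbonyl)methyl]-6-ethoxy-4-methyl-6-oxohex-4-enoic acid
Product: 8 ethyl (2E,4R)-4-[bis(methoxycarbonyl)methyl]-7-diazo-3-methyl-6-oxohept-2-enoate, via mixed isobutyl carbonic anhydride 7 (not isolated)
Conditions: i-BuOCOCl, N-methylmorpholine, THF, −15 °C; then CH2N2, Et2O, 0 °C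
Reagents that add atoms: diazomethane, C=[N+]=[N-]
Why: First half of the Arndt–Eistert homologation: the mixed carbonic anhydride acylates diazomethane. The β,β-disubstituted enoate is a poor dipolarophile and should survive a small excess of diazomethane at 0 °C.

Step 5
Reactants: 8 ethyl (2E,4R)-4-[bis(methoxycarbonyl)methyl]-7-diazo-3-methyl-6-oxohept-2-enoate
Product: 10 1-ethyl 7-methyl (2E,4R)-4-[bis(methoxycarbonyl)methyl]-3-methylhept-2-enedioate, via ketene 9 (not isolated)
Conditions: PhCO2Ag (10 mol%), Et3N, MeOH, rt, dark
Reagents that add atoms: methanol, CO
Why: Silver-catalysed Wolff rearrangement: loss of N2 with 1,2-shift of the C6 methylene gives ketene 9, which methanol traps as the C8 methyl ester. The stereocentre is β to the migrating carbon and is not touched.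

Step 6
Reactants: 10 1-ethyl 7-methyl (2E,4R)-4-[bis(methoxycarbonyl)methyl]-3-methylhept-2-enedioate; 11 acrolein
Product: 12 1-ethyl 7-methyl (2E,4S)-4-[1,1-bis(methoxycarbonyl)-4-oxobutyl]-3-methylhept-2-enedioate
Conditions: 11 (1.5 equiv), DBU (10 mol%), MeCN, −20 → 0 °C
Reagents that add atoms: none
Why: Base-catalysed Michael addition of the tertiary malonate carbanion to acrolein makes C4 quaternary (still achiral) and installs C1–C3 with C1 as the aldehyde. C5 cannot epimerize, because after the homologation no carbonyl group is α to C6 and a retro-Michael path is closed; the descriptor changes to S only because C4 now outranks C10.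

Step 7
Reactants: 12 1-ethyl 7-methyl (2E,4S)-4-[1,1-bis(methoxycarbonyl)-4-oxobutyl]-3-methylhept-2-enedioate
Product: 14 9-ethyl 4,4-dimethyl (1S,5S,9S,10R)-1-hydroxy-10-methyl-8-oxo-trans-decalin-4,4,9-tricarboxylate (labdane numbering), via ring A disamarium alkoxide enolate 13 (not isolated)
Conditions: SmI2 (2.5 equiv), HMPA (10 equiv), THF, −78 → 0 °C, 12 added slowly; then aq. pH 7 buffer
Reagents that add atoms: none
Why: SmI2–HMPA transfers one electron to the aldehyde, the most easily reduced group of 12, and the C1 ketyl adds 6-exo-trig to C10, the β-carbon of the enoate, closing ring A; a second electron turns the C9 radical into the trivalent samarium ester enolate 13. Because this enolate is formed only at C9, it can only attack the C8 methyl ester, a 6-exo-trig Dieckmann-type acylation that closes ring B and expels methoxide, whereas a base would enolize C7 instead. The closest known reaction type is the samarium diiodide ketyl–olefin cyclization onto unsaturated esters with intramolecular trapping of the samarium enolate (aldol commonly, ester acylation more rarely). C10 is set relative to C5 by allylic 1,3-strain: the C5–H bond eclipses the C10=C9 bond (C9 carries only H cis to C5) and the ketyl arrives on the face that holds its tether through C4, so the methyl ends trans to H5 and C9 equatorial. C1 is set in the chair by the bulky HMPA-solvated O–Sm group taking the equatorial position, trans to the enoate arm on the new ring, which places the oxygen cis to the C10 methyl. C9 is an epimerizable β-keto ester centre that should settle equatorial (hydrogen bond to the C1 hydroxyl) and is made planar again in step 10. The step needs reduction of the aldehyde in preference to the enoate and esters, and a live enolate, both secured by the reduction potentials and the absence of a proton source; it also needs acylation at C8 and not at the C4 esters, secured because C9 is anti to C4 in the chair. The gem-diester at C4 biases the chain toward ring closure.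

Step 8
Reactants: 15 (E)-3-methylpent-2-en-4-yn-1-ol
Product: 16 (E)-3-methylpenta-2,4-dien-1-ol
Conditions: H2 (1 atm), Pd/CaCO3 poisoned with Pb(OAc)2, quinoline, EtOAc, rt
Reagents that add atoms: none
Why: Semihydrogenation of the terminal alkyne over lead-poisoned palladium stops at the alkene. The trisubstituted (E)-alkene is not touched, so the geometry of the enynol is carried into the diene.

Step 9
Reactants: 16 (E)-3-methylpenta-2,4-dien-1-ol
Product: 17 (E)-5-bromo-3-methylpenta-1,3-diene
Conditions: PBr3 (0.4 equiv), Et2O, −10 °C
Reagents that add atoms: phosphorus tribromide, BrP(Br)Br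
Why: Conversion of a primary allylic alcohol into the bromide (SN2 displacement on the bromophosphite). Low temperature limits allylic transposition, and the (E)-isomer is also the more stable one.

Step 10
Reactants: 14 9-ethyl 4,4-dimethyl (1S,5S,9S,10R)-1-hydroxy-10-methyl-8-oxo-trans-decalin-4,4,9-tricarboxylate; 17 (E)-5-bromo-3-methylpenta-1,3-diene
Product: 18 9-ethyl 4,4-dimethyl (1S,5S,9S,10R)-1-hydroxy-10-methyl-9-[(2E)-3-methylpenta-2,4-dienyl]-8-oxo-trans-decalin-4,4,9-tricarboxylate (labdane numbering)
Conditions: 17 (1.5 equiv), K2CO3, acetone, 50 °C
Reagents that add atoms: none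
Why: C-Alkylation of a β-keto ester enolate with a primary allylic bromide (SN2). The electrophile should enter trans to the C10 methyl, but the configuration at C9 is of no consequence because it is made planar in step 11; carbonate does not deprotonate the C1 hydroxyl.

Step 11
Reactants: 18 9-ethyl 4,4-dimethyl (1S,5S,9S,10R)-1-hydroxy-10-methyl-9-[(2E)-3-methylpenta-2,4-dienyl]-8-oxo-trans-decalin-4,4,9-tricarboxylate
Product: 19 methyl (1S,5R,9S,10R)-1-hydroxy-10-methyl-9-[(2E)-3-methylpenta-2,4-dienyl]-8-oxo-trans-decalin-4-carboxylate (labdane numbering; C4 epimers)
Conditions: LiCl, H2O, DMSO, 150 °C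
Reagents that add atoms: none
Why: Krapcho dealkoxycarbonylation: chloride dealkylates the C9 ethyl ester and one C4 methyl ester (SN2 at the O-alkyl carbon), each carboxylate loses CO2, and water protonates the resulting enol(ate). At C9 the proton should be delivered axially on the face trans to the C10 methyl, which places the side chain equatorial as in 23; C4 becomes a CH of no stereochemical consequence.

Step 12
Reactants: 19 methyl (1S,5R,9S,10R)-1-hydroxy-10-methyl-9-[(2E)-3-methylpenta-2,4-dienyl]-8-oxo-trans-decalin-4-carboxylate
Product: 20 methyl (1S,5R,9R,10R)-1-hydroxy-10-methyl-8-methylidene-9-[(2E)-3-methylpenta-2,4-dienyl]-trans-decalin-4-carboxylate (labdane numbering; C4 epimers)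
Conditions: Ph3PCH3Br, KOtBu (4 equiv each), toluene, rt → 60 °C
Reagents that add atoms: methyltriphenylphosphonium bromide, C[P+](c1ccccc1)(c1ccccc1)c1ccccc1.[Br-]
Why: Wittig methylenation of a hindered cyclohexanone, with excess ylide to compensate for the alkoxide formed at C1. Under the basic conditions the C9 epimers can interconvert, and the epimer with the equatorial side chain, whose carbonyl is open on the face trans to the C10 methyl, should be the one that is olefinated.

Step 13
Reactants: 20 methyl (1S,5R,9R,10R)-1-hydroxy-10-methyl-8-methylidene-9-[(2E)-3-methylpenta-2,4-dienyl]-trans-decalin-4-carboxylate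
Product: 22 methyl (1S,4R,5S,9R,10S)-1-hydroxy-4,10-dimethyl-8-methylidene-9-[(2E)-3-methylpenta-2,4-dienyl]-trans-decalin-4-carboxylate (labdane numbering), via dilithium alkoxide enolate 21 (not isolated)
Conditions: LiN(iPr)2 (2.5 equiv), THF, −78 → −20 °C; MeI (1.5 equiv), −78 → −20 °C; then H2O
Reagents that add atoms: iodomethane, CI
Why: Alkylation of an exocyclic ester enolate, here as the alkoxide–enolate dianion 21: iodomethane should approach C4 trans to the syn-axial C10 methyl, along the equatorial trajectory, so the new methyl is equatorial and the ester axial and cis to the C10 methyl (4R). The hindered lithium alkoxide at C1 is a poor nucleophile at low temperature and should not be methylated.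

Step 14
Reactants: 22 methyl (1S,4R,5S,9R,10S)-1-hydroxy-4,10-dimethyl-8-methylidene-9-[(2E)-3-methylpenta-2,4-dienyl]-trans-decalin-4-carboxylate
Product: 23 methyl (1R,4S,4aS,5R,8aS)-4-acetoxy-1,4a-dimethyl-6-methylidene-5-[(2E)-3-methylpenta-2,4-dien-1-yl]decahydronaphthalene-1-carboxylate (labdane numbering: 1S,4R,5S,9R,10S)
Conditions: Ac2O, DMAP, Et3N, CH2Cl2, rt
Reagents that add atoms: acetic anhydride, CC(=O)OC(C)=O
Why: DMAP-catalysed acylation of the secondary, equatorial C1 alcohol. The mildly basic medium leaves the diene, the exocyclic alkene and the ester untouched, and C1 keeps its configuration.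

## Compound list

1 | ethyl (E)-3-methyl-4-oxobut-2-enoate | CCOC(=O)/C=C(\C)C=O | starting material
2 | (formylmethylene)triphenylphosphorane | O=CC=P(c1ccccc1)(c1ccccc1)c1ccccc1 | starting material
3 | ethyl (2E,4E)-3-methyl-6-oxohexa-2,4-dienoate | CCOC(=O)/C=C(C)/C=C/C=O | intermediate
4 | dimethyl malonate | COC(=O)CC(=O)OC | starting material
5 | ethyl (2E,4R)-4-[bis(methoxycarbonyl)methyl]-3-methyl-6-oxohex-2-enoate | COC(=O)C(C(=O)OC)[C@@H](CC=O)/C(C)=C/C(=O)OCC | intermediate
6 | (3R,4E)-3-[bis(methoxycarbonyl)methyl]-6-ethoxy-4-methyl-6-oxohex-4-enoic acid | COC(=O)C(C(=O)OC)[C@@H](CC(=O)O)/C(C)=C/C(=O)OCC | intermediate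
7 | mixed isobutyl carbonic anhydride of acid 6 | COC(=O)C(C(=O)OC)[C@@H](CC(=O)OC(=O)OCC(C)C)/C(C)=C/C(=O)OCC | intermediate
8 | ethyl (2E,4R)-4-[bis(methoxycarbonyl)methyl]-7-diazo-3-methyl-6-oxohept-2-enoate | COC(=O)C(C(=O)OC)[C@@H](CC(=O)C=[N+]=[N-])/C(C)=C/C(=O)OCC | intermediate
9 | ketene, ethyl (2E,4R)-4-[bis(methoxycarbonyl)methyl]-3-methyl-7-oxohepta-2,6-dienoate | COC(=O)C(C(=O)OC)[C@@H](CC=C=O)/C(C)=C/C(=O)OCC | intermediate
10 | 1-ethyl 7-methyl (2E,4R)-4-[bis(methoxycarbonyl)methyl]-3-methylhept-2-enedioate | COC(=O)C(C(=O)OC)[C@@H](CCC(=O)OC)/C(C)=C/C(=O)OCC | intermediate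
11 | acrolein | C=CC=O | starting material
12 | 1-ethyl 7-methyl (2E,4S)-4-[1,1-bis(methoxycarbonyl)-4-oxobutyl]-3-methylhept-2-enedioate (key-step precursor) | O=CCCC(C(=O)OC)(C(=O)OC)[C@@H](CCC(=O)OC)/C(C)=C/C(=O)OCC | intermediate
13 | ring A disamarium alkoxide ester enolate (C1–C10 bond formed, C9 enolate) | CCOC(O[Sm](I)I)=C[C@]1(C)[C@@H](O[Sm](I)I)CCC(C(=O)OC)(C(=O)OC)[C@H]1CCC(=O)OC | intermediate
14 | 9-ethyl 4,4-dimethyl (1S,5S,9S,10R)-1-hydroxy-10-methyl-8-oxo-trans-decalin-4,4,9-tricarboxylate (labdane numbering; OH and C9 ester cis to the C10 methyl, H5 trans) | CCOC(=O)[C@@H]1C(=O)CC[C@H]2[C@@]1(C)[C@@H](O)CCC2(C(=O)OC)C(=O)OC | intermediate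
15 | (E)-3-methylpent-2-en-4-yn-1-ol | C#C/C(C)=C/CO | starting material
16 | (E)-3-methylpenta-2,4-dien-1-ol | C=C/C(C)=C/CO | intermediate
17 | (E)-5-bromo-3-methylpenta-1,3-diene | C=C/C(C)=C/CBr | intermediate
18 | 9-ethyl 4,4-dimethyl (1S,5S,9S,10R)-1-hydroxy-10-methyl-9-[(2E)-3-methylpenta-2,4-dienyl]-8-oxo-trans-decalin-4,4,9-tricarboxylate (side chain trans, C9 ester cis to the C10 methyl) | CCOC(=O)[C@]1(C/C=C(C)/C=C)C(=O)CC[C@H]2[C@@]1(C)[C@@H](O)CCC2(C(=O)OC)C(=O)OC | intermediate
19 | methyl (1S,5R,9S,10R)-1-hydroxy-10-methyl-9-[(2E)-3-methylpenta-2,4-dienyl]-8-oxo-trans-decalin-4-carboxylate (side chain cis to the C10 methyl; C4 epimers) | C=C/C(C)=C/C[C@@H]1C(=O)CC[C@H]2[C@@]1(C)[C@@H](O)CCC2C(=O)OC | intermediate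
20 | methyl (1S,5R,9R,10R)-1-hydroxy-10-methyl-8-methylidene-9-[(2E)-3-methylpenta-2,4-dienyl]-trans-decalin-4-carboxylate (C4 epimers) | C=C/C(C)=C/C[C@@H]1C(=C)CC[C@H]2[C@@]1(C)[C@@H](O)CCC2C(=O)OC | intermediate
21 | dilithium alkoxide ester enolate of 20 | C=C/C(C)=C/C[C@@H]1C(=C)CC[C@H]2[C@@]1(C)[C@@H](O[Li])CCC2=C(OC)O[Li] | intermediate
22 | methyl (1S,4R,5S,9R,10S)-1-hydroxy-4,10-dimethyl-8-methylidene-9-[(2E)-3-methylpenta-2,4-dienyl]-trans-decalin-4-carboxylate | C=C/C(C)=C/C[C@@H]1C(=C)CC[C@H]2[C@@]1(C)[C@@H](O)CC[C@@]2(C)C(=O)OC | intermediate
23 | methyl (1R,4S,4aS,5R,8aS)-4-acetoxy-1,4a-dimethyl-6-methylidene-5-[(2E)-3-methylpenta-2,4-dien-1-yl]decahydronaphthalene-1-carboxylate | C=C/C(C)=C/C[C@@H]1C(=C)CC[C@H]2[C@@]1(C)[C@@H](OC(C)=O)CC[C@@]2(C)C(=O)OC | target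

## Step count and least certain steps

Total: 14 steps. Longest linear sequence: 12 steps (steps 1–7 and 10–14); steps 8 and 9 make the side-chain bromide.

**Step 7 (key step).** The most likely failure is protonation of the trivalent samarium enolate at C9, a hindered neopentyl-type nucleophile, before it acylates the C8 methyl ester, so that only ring A closes. The six-membered ketyl addition to fully substituted C10 may also be slow enough for pinacol coupling or simple reduction of the aldehyde to compete. A base-mediated Dieckmann closure of the ring A product is not a remedy, because a base would enolize C7 and acylate the wrong esters. The fallback makes the acyl acceptor more reactive at no cost in steps. It sets out from diazoketone 8, whose Wolff rearrangement (PhCO2Ag, Et3N) in 2,2,2-trifluoroethanol gives the 2,2,2-trifluoroethyl ester F1. Addition to acrolein as in step 6 gives the aldehyde F2, and the SmI2 cascade on F2 expels trifluoroethoxide and returns to the route at 14.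

**Step 2.** Facial selectivity may be insufficient with an alkenyl β-substituent, and some addition at the δ-carbon of the extended iminium ion is possible; every later stereocentre depends on this one. The fallback replaces catalyst control by resolution. It sets out from 3 and 4: pyrrolidine and benzoic acid (catalytic) give the racemic aldehyde F3, Pinnick oxidation gives the racemic acid F4, and crystallization with 1-phenylethylamine (whichever enantiomer gives the less soluble salt of the wanted acid) gives the salt F5. Acidification returns to the route at 6.

**Step 10.** O-Alkylation, or slow C-alkylation at a carbon next to quaternary C10 (vicinal quaternary centres) while the allylic bromide degrades, is the main concern. The fallback uses a soft π-allyl electrophile, for which O-allylation is reversible. It sets out from 16, which with methyl chloroformate and pyridine gives the allylic methyl carbonate F6. Reaction of 14 with F6 and Pd(PPh3)4 (catalytic zerovalent palladium, THF, rt; Tsuji–Trost allylation) returns to the route at 18.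

**Step 11.** Thermal loss of the diene (dimerization, polymerization) during the hours at 150 °C that the C4 ester needs is the most likely problem. Lactonization of the C1 hydroxyl onto the neighbouring C9 ester could also slow the dealkylation. The fallback carries the side chain as a robust enyne. It sets out from 15, which with PBr3 gives the bromide F7. Alkylation of 14 with F7 (K2CO3, acetone) gives the β-keto ester F8, the same LiCl/DMSO treatment gives the enyne ketone F9, and semihydrogenation over Pd/CaCO3 poisoned with Pb(OAc)2 returns to the route at 19.

**Step 12.** The basic ylide may enolize the hindered C8 ketone, which stalls the olefination and lets C9 drift toward the axial epimer; the equatorial side chain has a syn-pentane contact with the C1 oxygen, so the equilibrium position is not secure. The fallback is a two-step Peterson olefination with a non-basic nucleophile. It sets out from 19, which with Me3SiCH2Li/CeCl3 (THF, −78 °C) gives the β-hydroxysilane F10 without enolization. Elimination with KH returns to the route at 20.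

**Step 13.** O-Methylation of the C1 alkoxide, or incomplete enolization of the aggregated dianion, is more likely than a facial problem. The fallback removes the alkoxide. It sets out from 20, which with Et3SiOTf and 2,6-lutidine gives the triethylsilyl ether F11. Enolization with LiN(iPr)2 and methylation with MeI give the methylated silyl ether F12, and Bu4NF returns to the route at 22.

## Further compounds

F1 | step 7 | 1-ethyl 7-(2,2,2-trifluoroethyl) (2E,4R)-4-[bis(methoxycarbonyl)methyl]-3-methylhept-2-enedioate | COC(=O)C(C(=O)OC)[C@@H](CCC(=O)OCC(F)(F)F)/C(C)=C/C(=O)OCC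
F2 | step 7 | 1-ethyl 7-(2,2,2-trifluoroethyl) (2E,4S)-4-[1,1-bis(methoxycarbonyl)-4-oxobutyl]-3-methylhept-2-enedioate | O=CCCC(C(=O)OC)(C(=O)OC)[C@@H](CCC(=O)OCC(F)(F)F)/C(C)=C/C(=O)OCC
F3 | step 2 | racemic ethyl (2E)-4-[bis(methoxycarbonyl)methyl]-3-methyl-6-oxohex-2-enoate | COC(=O)C(C(=O)OC)C(CC=O)/C(C)=C/C(=O)OCC
F4 | step 2 | racemic (4E)-3-[bis(methoxycarbonyl)methyl]-6-ethoxy-4-methyl-6-oxohex-4-enoic acid | COC(=O)C(C(=O)OC)C(CC(=O)O)/C(C)=C/C(=O)OCC
F5 | step 2 | 1-phenylethylammonium salt of acid 6 (cation drawn without its configuration) | COC(=O)C(C(=O)OC)[C@@H](CC(=O)[O-])/C(C)=C/C(=O)OCC.CC([NH3+])c1ccccc1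
F6 | step 10 | methyl (2E)-3-methylpenta-2,4-dien-1-yl carbonate | C=C/C(C)=C/COC(=O)OC
F7 | step 11 | (E)-5-bromo-3-methylpent-3-en-1-yne | C#C/C(C)=C/CBr
F8 | step 11 | 9-ethyl 4,4-dimethyl (1S,5S,9S,10R)-1-hydroxy-10-methyl-9-[(2E)-3-methylpent-2-en-4-ynyl]-8-oxo-trans-decalin-4,4,9-tricarboxylate | CCOC(=O)[C@]1(C/C=C(C)/C#C)C(=O)CC[C@H]2[C@@]1(C)[C@@H](O)CCC2(C(=O)OC)C(=O)OC
F9 | step 11 | methyl (1S,5R,9S,10R)-1-hydroxy-10-methyl-9-[(2E)-3-methylpent-2-en-4-ynyl]-8-oxo-trans-decalin-4-carboxylate (C4 epimers) | C#C/C(C)=C/C[C@@H]1C(=O)CC[C@H]2[C@@]1(C)[C@@H](O)CCC2C(=O)OC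
F10 | step 12 | methyl (1S,5R,9S,10R)-1,8-dihydroxy-10-methyl-9-[(2E)-3-methylpenta-2,4-dienyl]-8-[(trimethylsilyl)methyl]-trans-decalin-4-carboxylate (C4 and C8 epimers) | C=C/C(C)=C/C[C@@H]1C(O)(C[Si](C)(C)C)CC[C@H]2[C@@]1(C)[C@@H](O)CCC2C(=O)OC
F11 | step 13 | triethylsilyl ether of 20 | C=C/C(C)=C/C[C@@H]1C(=C)CC[C@H]2[C@@]1(C)[C@@H](O[Si](CC)(CC)CC)CCC2C(=O)OC
F12 | step 13 | triethylsilyl ether of 22 | C=C/C(C)=C/C[C@@H]1C(=C)CC[C@H]2[C@@]1(C)[C@@H](O[Si](CC)(CC)CC)CC[C@@]2(C)C(=O)OC
A1 | alternative 1 | (1E,3E)-1-(tert-butyldimethylsilyloxy)-5-(4-methoxybenzyloxy)penta-1,3-diene | CC(C)(C)[Si](C)(C)O/C=C/C=C/COCc1ccc(OC)cc1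
A2 | alternative 1 | (2E)-6-bromo-2-methylhepta-2,6-dienal | O=C/C(C)=C/CCC(Br)=C
A3 | alternative 1 | 6-(3-bromobut-3-en-1-yl)-2-(tert-butyldimethylsilyloxy)-5-[(4-methoxybenzyloxy)methyl]-1-methylcyclohex-3-ene-1-carbaldehyde (ring A aldehyde, configuration as in the SMILES) | O=C[C@]1(C)[C@@H](O[Si](C)(C)C(C)(C)C)C=C[C@@H](COCc2ccc(OC)cc2)[C@H]1CCC(Br)=C
A4 | alternative 2 | methyl (2E,7S)-7-[2-(tert-butyldimethylsilyloxy)ethyl]-8-methyl-6-methylidene-9-oxoundeca-2,10-dienoate (C8 epimers) | C=CC(=O)C(C)[C@H](CCO[Si](C)(C)C(C)(C)C)C(=C)CC/C=C/C(=O)OC
A5 | alternative 2 | methyl 9-[2-(tert-butyldimethylsilyloxy)ethyl]-10-methyl-8-methylidene-1-oxo-trans-decalin-4-carboxylate (labdane numbering, configuration as in the SMILES) | CC(C)(C)[Si](C)(C)OCC[C@@H]1C(=C)CC[C@H]2[C@@]1(C)C(=O)CC[C@@H]2C(=O)OC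
A6 | alternative 3 | methyl 2-[6-(tert-butyldimethylsilyloxy)-4-(methoxycarbonyloxy)-3-methylidenehexyl]-4-hydroxy-3-methylbenzoate (racemic carbonate) | COC(=O)OC(CCO[Si](C)(C)C(C)(C)C)C(=C)CCc1c(C)c(O)ccc1C(=O)OC
A7 | alternative 3 | methyl 9-[2-(tert-butyldimethylsilyloxy)ethyl]-10-methyl-8-methylidene-1-oxo-1,6,7,8,9,10-hexahydronaphthalene-4-carboxylate (labdane numbering, cyclohexa-2,4-dienone) | CC(C)(C)[Si](C)(C)OCC[C@@H]1C(=C)CCC2=C(C(=O)OC)C=CC(=O)[C@@]12C
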